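The question is how the way free monomer enters the vessel changes the share of it that ends in chains.

| flask | free monomer | initiator | remark | time |
|---|---|---|---|---|
| south | 0.10 M | 5.0 mM | a single well-mixed tank run continuously and read at steady state, 4.0 d in it on average |  |
| east | 0.10 M (fed, over 3.20 d) | 5.0 mM | all but free monomer at the start; free monomer goes in evenly over 3.20 d, the run ends at 4.0 d | 4.0 d |
| north-east | 0.10 M | 5.0 mM | a closed flask charged with all of it at once and left for 4.0 d | 4.0 d |

1. the set-up with the highest share of monomer in chains in all that became monomer in chains or side product or uncatalysed product, at the outlet or at the end ("none" if the first two lie within 2 percentage points) (south / east / north-east / none)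
2. share of monomer in chains in all that became monomer in chains or side product or uncatalysed product, at the outlet or at the end, south
3. share of monomer in chains in all that became monomer in chains or side product or uncatalysed product, at the outlet or at the end, east
4. share of monomer in chains in all that became monomer in chains or side product or uncatalysed product, at the outlet or at the end, north-east

- percentages count the free monomer that a species holds: one side product counts as two
- where a step has two of a species, its rate is k times that concentration squared, and two are used at each turn
- the stated concentrations are those of everything mixed, before any reaction; amounts are the same in each set-up
- the feed brings no volume worth counting
- run time (east): 4.0 d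

    free monomer + monomer in chains → side product (k1 = 0.29 L mol⁻¹ h⁻¹)
    free monomer → uncatalysed product (k2 = 0.073 h⁻¹)
    free monomer + initiator → living end + monomer in chains (k3 = 14 L mol⁻¹ h⁻¹)
    free monomer + living end → monomer in chains + living end, rate k4*[living end]*[free monomer] (k4 = 13 L mol⁻¹ h⁻¹)
    2 initiator → spent initiator (k5 = 9.2 L mol⁻¹ h⁻¹)

The reckoning here turns the constants into half-lives at the charged amounts, fastest first, starting with north-east.

- In north-east, initiator at the full charge of free monomer halves by chain starting in 0.495 h, far sooner than its first half-life of 10.9 h on the way to spent initiator, so nearly all of it should become living end.
- Free monomer in north-east then has two ways of similar pace: growth on living end, with a half-life of 10.7 h, and the uncatalysed step, with 9.50 h.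
- Both ways are first order in free monomer, so their ratio stays put as it falls. This split ratio g, a selectivity factor, is the growth constant times the living end L, divided by the uncatalysed constant, and at L equal to the initiator charge it is 0.890.
- The share in chains is then g divided by one plus g, which is 47.1% for north-east before the side step is counted.
- The side step is slower, with a half-life of 23.9 h even if the whole charge stood in chains, so it should trim that share and not overturn it.
- With initiator at its charge, its two ways run equally fast at 6.57 mM of free monomer, and east, starting from none, needs 5.05 h of feed to reach that level even with nothing consumed. East should therefore hold less living end and a smaller g than north-east.
- The reckoning stops there: north-east should stand above east, near 47.1% less the side step, and south is left unranked.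
- The forecast names north-east, with 35.6% for south, 29.9% for east and 40.2% for north-east, holding that in east “starved monomer lets initiator dimerise”.
- The simulation gives north-east, with 35.6% for south, 29.8% for east and 40.2% for north-east.

At the end, living end stood at 0.00483 M in north-east and 0.00297 M in east, so g is 0.861 in north-east, above the 0.529 of east, and these give 46.3% and 34.6% before the side step, beside readings of 40.2% and 29.8%. In the neighbour of north-east charged with 0.020 M of initiator, living end stood at 0.0173 M, g is 3.08, the split gives 75.5%, and that flask read 70.4%.

Its constants are made up; the rest is arithmetic.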